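All constants belong to no real substance; the run is a simulation.

You read this flask at 2.5 min, so you want a rule for L.G that keeps the clock out as far as it can.

L 2.0 M; G 2.60 M; time 2.5 min

    L + G → L.G (k1 = 0.00207 L mol⁻¹ s⁻¹)
    L + G → D (k2 = 7.37 × 10⁻⁵ L mol⁻¹ s⁻¹)
    G + L.G → G.L.G (k3 = 0.00185 L mol⁻¹ s⁻¹)
    G + D → G.L.G (k4 = 0.00284 L mol⁻¹ s⁻¹)
    Q ⇌ L.G, rate k5*(cs5 - [L.G]) while solid is left; crystals form when [L.G] > cs5 (cs5 = 1.1 M, k5 = 0.310 s⁻¹)

- L.G and Q together at 2.5 min, in percent of the L charged
- concentration of L.G in solution at 2.5 min, in percent of saturation

Here is my rule. L and dissolved L.G are both used at first order in G, so when you divide their rate equations, G cancels. While no crystals form, the share of L.G then depends on s, the part of L left, and on the step ratio, the constant for L.G going on to G.L.G divided by the sum of the two constants that use L: ρ = 0.863, a selectivity factor. Equal steps, ρ = 1, are the zero of the scale. With b = 0.966, the part of used L that becomes L.G, the share is b(s^ρ − s)/(1 − ρ).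

Before reckoning, weigh each number:

| Number | Test | Weight |
|---|---|---|
| Solubility, dissolution coefficient | The rule's peak, bρ^(ρ/(1 − ρ)), is 38.2%, or 0.763 M, below 1.1 M | None without crystals |
| Constant of L to D | Half-life of L 60 min against 2.1 min | Small, through b |
| Constant of D to G.L.G | Absent from the rule | None in the rule |
| Step ratio | Peak 38.2% against 35.5% at equal steps with the same b, which tests ρ near 1 only | Large, reckoned below |

So s and the step ratio must both be known well. With G held at its charge, s is 43.3% and the rule gives 37.1%. But G falls with every L used, so I take its mean, 2.03 M. Then s is 52.0%, and I commit to 34.3% and 62.5% of saturation. Set ρ to 0, so that no L.G goes on to G.L.G, and the same s gives b(1 − s) = 46.4%, which is the weight of the step ratio.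

The forecast gives 33.7% and 61.3%, on the ground that “no crystals ever form”; my yield stands slightly above its figure.

The flask gives 33.7% and 61.3%, with Q at 0% and L at 53.5% at 2.50 min. Put that L reading into the rule with ρ = 0.863, and it returns 33.8%. Now take the neighbour flask charged with 1.0 M of G, which is 0.500 equiv to L. There L stands at 78.8%, and the same ρ returns 18.4%. That neighbour flask reads 18.4%.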